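**Retrosynthetic overview**
1. The imide ring comes last: (E)-selective Wittig reaction of a C12 aldehyde with the maleimide-derived phosphorus ylide, then O-acetylation. The 7β-oxygen and the 8(17)-methylene come from a C7 ketone (α-methylenation, Luche reduction).
2. The C7 ketone with its C9 cyanomethyl arm comes from the C9 ketone of a bicyclic enone by dehydrogenation, 1,2-addition of LiCH2CN and oxidative 1,3-transposition. The 2α-chlorine is put on by site-selective C–H chlorination once ring A is saturated.
3. Ring A is closed in the key step. A regiodefined C9–C10 enolate on ring B adds to vinyltriphenylphosphonium (bond C1–C10), and the ylide so formed closes onto the C3 aldehyde (bond C2–C3, first as C2=C3).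
4. Enabling feature: in ring A the unsubstituted two-carbon bridge C1–C2 spans C10 and C3. C10 is α to a C9 carbonyl and becomes the methyl-bearing quaternary ring-fusion atom. C3 sits on the fully substituted C4 (gem-dimethyl), so it can be a non-enolisable aldehyde.
5. Ring order: ring B is bought (2-methylcyclohex-2-enone; C5 and the C4–C5 bond come from an enantioselective Mukaiyama–Michael addition), ring A is formed in the key step, the imide ring is appended at the end.

Key step: step 3

Convention: locants and α/β follow labdane numbering (ring A = C1–C5, C10 with the gem-dimethyl carbon C4; ring B = C5–C10; C11 and C12 on C9; C17 on C8; the C10 methyl is β).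
The oxazaborolidinium catalyst of step 1 is defined as the enantiomer that gives the (R) adduct 3.

Step 1
Reactants: 1 2-methylcyclohex-2-en-1-one; 2 1-methoxy-2-methyl-1-(trimethylsilyloxy)prop-1-ene
Product: 3 methyl 2-methyl-2-[(1R)-2-methyl-3-(trimethylsilyloxy)cyclohex-2-en-1-yl]propanoate
Conditions: 3,3-diphenyl-1-(o-tolyl)tetrahydropyrrolo[1,2-c][1,3,2]oxazaborole (20 mol%, the enantiomer that gives 3), Tf2NH (20 mol%), Ph3PO (25 mol%), toluene, −20 °C; non-aqueous work-up (pentane, basic alumina)
Reagents that add atoms: none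
Why: Catalytic enantioselective Mukaiyama–Michael addition: the cationic oxazaborolidinium Lewis acid binds the enone carbonyl and exposes one face of C5 to the ketene acetal, and silyl transfer to the enolate oxygen traps the C9–C10 enolate as its silyl enol ether, so C5 is the only stereocentre and the later site of C–C bond formation is fixed.

Step 2
Reactants: 3 methyl 2-methyl-2-[(1R)-2-methyl-3-(trimethylsilyloxy)cyclohex-2-en-1-yl]propanoate
Product: 4 2-methyl-2-[(1R)-2-methyl-3-(trimethylsilyloxy)cyclohex-2-en-1-yl]propanal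
Conditions: i-Bu2AlH (1.1 equiv), CH2Cl2, −78 °C; cold aq. Rochelle salt (pH 8)
Reagents that add atoms: none
Why: Partial reduction of an ester with i-Bu2AlH: the tetrahedral aluminium hemiacetal of the hindered α,α-dimethyl ester should persist at −78 °C and give the aldehyde only on work-up, while the silyl enol ether is inert to the hydride.

Step 3
Reactants: 4 2-methyl-2-[(1R)-2-methyl-3-(trimethylsilyloxy)cyclohex-2-en-1-yl]propanal; 5 triphenyl(vinyl)phosphonium bromide
Product: 8 trans-fused 4,4,10-trimethyldecal-2-en-9-one (5α-H, 10β-CH3), via tetrabutylammonium enolate 6 (not isolated), via keto phosphorus ylide 7 (not isolated)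
Conditions: 5 (1.2 equiv), Bu4N[Ph3SiF2] (1.1 equiv), THF, −40 °C → 50 °C
Reagents that add atoms: none
Why: Fluoride removes the silyl group to give the ammonium enolate 6, which adds through C10 to the vinylphosphonium salt (bond C1–C10) and so generates the non-stabilised ylide 7; 7 then closes onto the neopentyl aldehyde in an intramolecular Wittig reaction (bond C2–C3, as the C2=C3 alkene) with loss of Ph3PO. The closest known reaction type is the Schweizer vinylphosphonium annulation (enolate Michael addition followed by intramolecular Wittig olefination). Ring A is closed in a 6-exo-trig mode at the aldehyde carbon (oxaphosphetane, then cycloreversion), which can only give the cis ring alkene. The one new stereocentre, C10, is controlled by C5: the bulky C5 substituent sits pseudo-axial on the enolate to avoid allylic strain with the C10 methyl, the electrophile enters anti to it, C1 ends trans to C4, and closure should give the trans-decalin with the 10β-methyl. The step needs C- over O-alkylation and reaction at C10 only: the silyl enol ether fixes the enolate regiochemistry, O-attack is reversible and cannot lead to a ring, and the ylide can neither reach the C9 ketone (four-membered ring) nor enolise the aldehyde.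

Step 4
Reactants: 8 trans-fused 4,4,10-trimethyldecal-2-en-9-one
Product: 9 trans-fused 4,4,10-trimethyldecala-2,7-dien-9-one
Conditions: IBX (2-iodoxybenzoic acid, 2.0 equiv), DMSO/fluorobenzene, 70 °C
Reagents that add atoms: none
Why: IBX dehydrogenation of a ketone to the enone through its enol: C8 is the only enolisable position because C10 is quaternary, so only the C7=C8 enone can form and the isolated ring A alkene is left alone.

Step 5
Reactants: 9 trans-fused 4,4,10-trimethyldecala-2,7-dien-9-one
Product: 10 9α-(cyanomethyl)-9β-hydroxy-4,4,10-trimethyl-trans-decala-2,7-diene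
Conditions: MeCN, n-BuLi, THF, −78 °C; then 9, −78 °C; H2O quench at −78 °C
Reagents that add atoms: acetonitrile, CC#N
Why: Kinetic 1,2-addition of lithioacetonitrile, a small hard carbanion, to the enone carbonyl at −78 °C, with a cold quench to prevent retro-addition and drift to the 1,4-adduct; the new C9 centre (attack anti to the 10β-methyl expected) is erased in step 6.

Step 6
Reactants: 10 9α-(cyanomethyl)-9β-hydroxy-4,4,10-trimethyl-trans-decala-2,7-diene
Product: 11 7-oxo-13,14,15,16,17-pentanorlabda-2,8-diene-12-nitrile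
Conditions: pyridinium chlorochromate [C5H5NH][CrO3Cl] (2 equiv), 4 Å molecular sieves, CH2Cl2, rt
Reagents that add atoms: none
Why: Babler–Dauben oxidative 1,3-transposition: the chromate ester of the tertiary allylic alcohol undergoes a [3,3] shift to C7 and is oxidised there, which moves the oxygen from C9 to C7 and leaves the cyanomethyl group on the C8=C9 alkene.

Step 7
Reactants: 11 7-oxo-13,14,15,16,17-pentanorlabda-2,8-diene-12-nitrile
Product: 12 7-oxo-13,14,15,16,17-pentanorlabdane-12-nitrile (5α-H, 9α-H)
Conditions: H2 (1 atm), 10% Pd/C, EtOAc, rt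
Reagents that add atoms: none
Why: Heterogeneous catalytic hydrogenation saturates the ring A alkene and the enone C8=C9 bond; hydrogen should reach C9 from the α-face opposite the axial 10β-methyl, which sets 9α-H with the cyanomethyl arm equatorial (β), and any double-bond isomer of 11 would converge on the same product.

Step 8
Reactants: 12 7-oxo-13,14,15,16,17-pentanorlabdane-12-nitrile
Product: 13 2α-chloro-7-oxo-13,14,15,16,17-pentanorlabdane-12-nitrile
Conditions: N-chloro-N-tert-butyl-3,5-bis(trifluoromethyl)benzamide (1.2 equiv), Cs2CO3 (0.5 equiv), benzene, visible light, 55 °C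
Reagents that add atoms: N-chloro-N-tert-butyl-3,5-bis(trifluoromethyl)benzamide, CC(C)(C)N(Cl)C(=O)c1cc(cc(c1)C(F)(F)F)C(F)(F)F
Why: Radical-chain C–H chlorination by a bulky electrophilic amidyl radical (hydrogen-atom abstraction, then chlorine-atom transfer from the N-chloroamide): C2 is the only methylene that is neither flanked by a quaternary carbon (C1, C3) nor deactivated by the ketone (C6, C8) or the nitrile (C11), and chlorine should reach the C2 radical from the equatorial α-side because the β-face is blocked by the syn-axial methyls on C4 and C10.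

Step 9
Reactants: 13 2α-chloro-7-oxo-13,14,15,16,17-pentanorlabdane-12-nitrile
Product: 17 2α-chloro-7-oxo-13,14,15,16-tetranorlabd-8(17)-ene-12-nitrile, via lithium enolate 14 (not isolated), via Mannich base 15 (not isolated), via trimethylammonium iodide 16 (not isolated)
Conditions: LiN(i-Pr)2 (1.05 equiv), THF, −78 °C; Me2N=CH2 I (Eschenmoser's salt), −78 °C → rt; MeI, rt; aq. NaHCO3, CH2Cl2, rt
Reagents that add atoms: N,N-dimethylmethyleneiminium iodide (Eschenmoser's salt), C=[N+](C)C.[I-]
Why: α-Methylenation of a ketone by kinetic enolisation, Mannich reaction with the preformed iminium salt, N-methylation and E1cB elimination: the amide base should remove the axial hydrogen at C8 and not at C6, where it is flanked by the two syn-axial methyls on C4 and C10, and bicarbonate is too weak to touch the 9α-hydrogen.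

Step 10
Reactants: 17 2α-chloro-7-oxo-13,14,15,16-tetranorlabd-8(17)-ene-12-nitrile
Product: 18 2α-chloro-7β-hydroxy-13,14,15,16-tetranorlabd-8(17)-ene-12-nitrile
Conditions: NaBH4, CeCl3·7H2O, MeOH, −78 → 0 °C
Reagents that add atoms: none
Why: Luche reduction: the cerium-modified borohydride attacks the enone carbonyl 1,2 and along the axial α-trajectory, which should give the equatorial 7β-alcohol.

Step 11
Reactants: 18 2α-chloro-7β-hydroxy-13,14,15,16-tetranorlabd-8(17)-ene-12-nitrile
Product: 19 2α-chloro-7β-hydroxy-13,14,15,16-tetranorlabd-8(17)-en-12-al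
Conditions: i-Bu2AlH (2.5 equiv), CH2Cl2, −78 °C; aq. Rochelle salt, then pH 5 buffer
Reagents that add atoms: water, O
Why: Reduction of a nitrile with i-Bu2AlH stops at the N-aluminio aldimine (one hydride transfer; the first equivalent is used by the hydroxyl group), and aqueous work-up hydrolyses it to the aldehyde.

Step 12
Reactants: 19 2α-chloro-7β-hydroxy-13,14,15,16-tetranorlabd-8(17)-en-12-al; 20 maleimide
Product: 22 (12E)-2α-chloro-7β-hydroxylabda-8(17),12-diene-15,16-dioic acid imide, via succinimide ylide 21 (not isolated)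
Conditions: PPh3 (1.3 equiv), 20 (1.3 equiv), THF, rt; then 19, THF/MeOH, 60 °C
Reagents that add atoms: none
Why: Wittig olefination with the stabilised ylide formed in the flask by conjugate addition of PPh3 to maleimide and proton shift; reversible betaine formation places the alkyl chain anti to the ring carbonyl, so the (E)-alkylidene succinimide is expected.

Step 13
Reactants: 22 (12E)-2α-chloro-7β-hydroxylabda-8(17),12-diene-15,16-dioic acid imide
Product: 23 (12E)-7β-acetoxy-2α-chlorolabda-8(17),12-diene-15,16-dioic acid imide (CNP0220384.1)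
Conditions: Ac2O, pyridine, 4-(dimethylamino)pyridine (cat.), CH2Cl2, 0 °C → rt; aq. NaHCO3 work-up
Reagents that add atoms: acetic anhydride, CC(=O)OC(C)=O
Why: Nucleophile-catalysed acylation of the secondary allylic alcohol; the imide N–H is far less nucleophilic, and any N-acetyl imide would be cleaved on the mild aqueous work-up.

**Compound list**
1 | 2-methylcyclohex-2-en-1-one | CC1=CCCCC1=O | starting material
2 | 1-methoxy-2-methyl-1-(trimethylsilyloxy)prop-1-ene | COC(O[Si](C)(C)C)=C(C)C | starting material
3 | methyl 2-methyl-2-[(1R)-2-methyl-3-(trimethylsilyloxy)cyclohex-2-en-1-yl]propanoate | C1CC[C@@H](C(C)(C)C(=O)OC)C(C)=C1O[Si](C)(C)C | intermediate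
4 | 2-methyl-2-[(1R)-2-methyl-3-(trimethylsilyloxy)cyclohex-2-en-1-yl]propanal | C1CC[C@@H](C(C)(C)C=O)C(C)=C1O[Si](C)(C)C | intermediate
5 | triphenyl(vinyl)phosphonium bromide | C=C[P+](c1ccccc1)(c1ccccc1)c1ccccc1.[Br-] | starting material
6 | tetrabutylammonium (3R)-2-methyl-3-(2-methyl-1-oxopropan-2-yl)cyclohex-1-en-1-olate (formed in the flask) | C1CC[C@@H](C(C)(C)C=O)C(C)=C1[O-].CCCC[N+](CCCC)(CCCC)CCCC | intermediate
7 | 2-methyl-3-(2-methyl-1-oxopropan-2-yl)-2-[2-(triphenylphosphoranylidene)ethyl]cyclohexan-1-one, ylide arm trans to the C5 side chain (formed in the flask) | C1CC[C@@H](C(C)(C)C=O)[C@](C)(CC=P(c2ccccc2)(c2ccccc2)c2ccccc2)C1=O | intermediate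
8 | trans-fused 4,4,10-trimethyldecal-2-en-9-one (5α-H, 10β-CH3) | C1CC[C@H]2C(C)(C)C=CC[C@]2(C)C1=O | intermediate
9 | trans-fused 4,4,10-trimethyldecala-2,7-dien-9-one | C1=CC[C@H]2C(C)(C)C=CC[C@]2(C)C1=O | intermediate
10 | 9α-(cyanomethyl)-9β-hydroxy-4,4,10-trimethyl-trans-decala-2,7-diene (expected C9 epimer; configuration at C9 is of no consequence) | C1=CC[C@H]2C(C)(C)C=CC[C@]2(C)[C@@]1(CC#N)O | intermediate
11 | 7-oxo-13,14,15,16,17-pentanorlabda-2,8-diene-12-nitrile | O=C1C[C@H]2C(C)(C)C=CC[C@]2(C)C(CC#N)=C1 | intermediate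
12 | 7-oxo-13,14,15,16,17-pentanorlabdane-12-nitrile (5α-H, 9α-H) | C1C(=O)C[C@H]2C(C)(C)CCC[C@]2(C)[C@H]1CC#N | intermediate
13 | 2α-chloro-7-oxo-13,14,15,16,17-pentanorlabdane-12-nitrile | C1C(=O)C[C@H]2C(C)(C)C[C@H](Cl)C[C@]2(C)[C@H]1CC#N | intermediate
14 | lithium C7–C8 enolate of 13 (formed in the flask) | C1=C(O[Li])C[C@H]2C(C)(C)C[C@H](Cl)C[C@]2(C)[C@H]1CC#N | intermediate
15 | 2α-chloro-17-(dimethylamino)-7-oxo-13,14,15,16-tetranorlabdane-12-nitrile (C8 epimers, of no consequence; formed in the flask) | CN(C)CC1C(=O)C[C@H]2C(C)(C)C[C@H](Cl)C[C@]2(C)[C@H]1CC#N | intermediate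
16 | 2α-chloro-7-oxo-17-(trimethylammonio)-13,14,15,16-tetranorlabdane-12-nitrile iodide (formed in the flask) | C[N+](C)(C)CC1C(=O)C[C@H]2C(C)(C)C[C@H](Cl)C[C@]2(C)[C@H]1CC#N.[I-] | intermediate
17 | 2α-chloro-7-oxo-13,14,15,16-tetranorlabd-8(17)-ene-12-nitrile | C=C1C(=O)C[C@H]2C(C)(C)C[C@H](Cl)C[C@]2(C)[C@H]1CC#N | intermediate
18 | 2α-chloro-7β-hydroxy-13,14,15,16-tetranorlabd-8(17)-ene-12-nitrile | C=C1[C@@H](O)C[C@H]2C(C)(C)C[C@H](Cl)C[C@]2(C)[C@H]1CC#N | intermediate
19 | 2α-chloro-7β-hydroxy-13,14,15,16-tetranorlabd-8(17)-en-12-al | C=C1[C@@H](O)C[C@H]2C(C)(C)C[C@H](Cl)C[C@]2(C)[C@H]1CC=O | intermediate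
20 | maleimide | O=C1C=CC(=O)N1 | starting material
21 | 3-(triphenylphosphoranylidene)pyrrolidine-2,5-dione (formed in the flask) | O=C1CC(=P(c2ccccc2)(c2ccccc2)c2ccccc2)C(=O)N1 | intermediate
22 | (12E)-2α-chloro-7β-hydroxylabda-8(17),12-diene-15,16-dioic acid imide | C=C1[C@@H](O)C[C@H]2C(C)(C)C[C@H](Cl)C[C@]2(C)[C@H]1C/C=C1\CC(=O)NC1=O | intermediate
23 | (12E)-7β-acetoxy-2α-chlorolabda-8(17),12-diene-15,16-dioic acid imide (CNP0220384.1) | C=C1[C@@H](OC(C)=O)C[C@H]2C(C)(C)C[C@H](Cl)C[C@]2(C)[C@H]1C/C=C1\CC(=O)NC1=O | target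

Total step count: 13. Longest linear sequence: 13 steps (from 1).

**Steps most likely to fail**

Step 8 (C–H chlorination). Site selectivity may be lost through hydrogen abstraction at C1, C3 or C6, or through enol-type α-chlorination of the ketone. The fallback sets out from 8 and returns at 13, and installs chlorine by polar chemistry through the ring A alkene before ring B is elaborated. Hydroboration–oxidation of 8 (BH3·SMe2; NaOH, H2O2) should put boron on C2 from the α-face and also reduce the C9 ketone, giving 4,4,10-trimethyl-trans-decalin-2α,9-diol F1. Dess–Martin periodinane then gives 4,4,10-trimethyl-trans-decalin-2,9-dione F2. Li[HB(s-Bu)3] at −78 °C should reduce only the C2 carbonyl, from the equatorial α-side, to 2β-hydroxy-4,4,10-trimethyl-trans-decalin-9-one F3. An Appel reaction (PPh3, CCl4) with inversion gives 2α-chloro-4,4,10-trimethyl-trans-decalin-9-one F4. F4 then takes the conditions of steps 4, 5 and 6 in turn, giving 2α-chloro-4,4,10-trimethyl-trans-decal-7-en-9-one F5, then 2α-chloro-9-(cyanomethyl)-9-hydroxy-4,4,10-trimethyl-trans-decal-7-ene F6, then 2α-chloro-7-oxo-13,14,15,16,17-pentanorlabd-8-ene-12-nitrile F7. Hydrogenation of F7 under the conditions of step 7 delivers 13.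

Step 3 (key annulation). Carbon–carbon bond formation at the hindered tetrasubstituted enolate carbon may be slow, O-alkylation may compete, or proton transfer may quench the ylide before ring closure. The fallback sets out from 4 and returns at 8, and splits the annulation into enolate allylation, aldehyde methylenation and ring-closing metathesis. Treatment of 4 with Bu4N[Ph3SiF2] and allyl bromide should give trans-2-allyl-2-methyl-3-(2-methyl-1-oxopropan-2-yl)cyclohexan-1-one F8. One equivalent of Ph3P=CH2 should methylenate only the aldehyde, giving 2-allyl-2-methyl-3-(2-methylbut-3-en-2-yl)cyclohexan-1-one F9. Second-generation Grubbs catalyst then closes ring A to 8.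

Step 1 (enantioselective conjugate addition). The α-methyl group may change how the enone binds to the catalyst and so erode facial selectivity. The fallback sets out from 2 and returns at 3; it sets the stereocentre on the unsubstituted enone and brings in the methyl group afterwards. Cyclohex-2-en-1-one F10 and 2 under catalysis by (R)-3,3-diphenyl-1-(o-tolyl)tetrahydropyrrolo[1,2-c][1,3,2]oxazaborole with Tf2NH should give methyl 2-methyl-2-[(1R)-3-(trimethylsilyloxy)cyclohex-2-en-1-yl]propanoate F11. MeLi followed by MeI (regiospecific enolate methylation, trans to the side chain) gives methyl 2-methyl-2-[(1R,2S)-2-methyl-3-oxocyclohexyl]propanoate F12. Silylation under equilibrating conditions (Me3SiCl, NaI, Et3N, MeCN) returns the tetrasubstituted silyl enol ether 3.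

**Further compounds**
F1 | step 8 | 4,4,10-trimethyl-trans-decalin-2α,9-diol (C9 epimers) | C1CC[C@H]2C(C)(C)C[C@H](O)C[C@]2(C)C1O
F2 | step 8 | 4,4,10-trimethyl-trans-decalin-2,9-dione | C1CC[C@H]2C(C)(C)CC(=O)C[C@]2(C)C1=O
F3 | step 8 | 2β-hydroxy-4,4,10-trimethyl-trans-decalin-9-one | C1CC[C@H]2C(C)(C)C[C@@H](O)C[C@]2(C)C1=O
F4 | step 8 | 2α-chloro-4,4,10-trimethyl-trans-decalin-9-one | C1CC[C@H]2C(C)(C)C[C@H](Cl)C[C@]2(C)C1=O
F5 | step 8 | 2α-chloro-4,4,10-trimethyl-trans-decal-7-en-9-one | C1=CC[C@H]2C(C)(C)C[C@H](Cl)C[C@]2(C)C1=O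
F6 | step 8 | 2α-chloro-9-(cyanomethyl)-9-hydroxy-4,4,10-trimethyl-trans-decal-7-ene | C1=CC[C@H]2C(C)(C)C[C@H](Cl)C[C@]2(C)[C@@]1(CC#N)O
F7 | step 8 | 2α-chloro-7-oxo-13,14,15,16,17-pentanorlabd-8-ene-12-nitrile | O=C1C[C@H]2C(C)(C)C[C@H](Cl)C[C@]2(C)C(CC#N)=C1
F8 | step 3 | trans-2-allyl-2-methyl-3-(2-methyl-1-oxopropan-2-yl)cyclohexan-1-one | C1CC[C@@H](C(C)(C)C=O)[C@](C)(CC=C)C1=O
F9 | step 3 | trans-2-allyl-2-methyl-3-(2-methylbut-3-en-2-yl)cyclohexan-1-one | C1CC[C@@H](C(C)(C)C=C)[C@](C)(CC=C)C1=O
F10 | step 1 | cyclohex-2-en-1-one | O=C1C=CCCC1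
F11 | step 1 | methyl 2-methyl-2-[(1R)-3-(trimethylsilyloxy)cyclohex-2-en-1-yl]propanoate | C1CC[C@@H](C(C)(C)C(=O)OC)C=C1O[Si](C)(C)C
F12 | step 1 | methyl 2-methyl-2-[(1R,2S)-2-methyl-3-oxocyclohexyl]propanoate | C1CC[C@@H](C(C)(C)C(=O)OC)[C@H](C)C1=O
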